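## The problem

2,3,4,7-Tetrabromoindole 14 is a planar, achiral bicycle in which a benzene ring (ring A) is fused through C3a–C7a to a pyrrole ring (ring B), with bromine on C2, C3, C4 and C7 and hydrogen only on N1, C5 and C6. There is no stereocentre, so the whole task is to put four bromines on exactly the right carbons. C4 and C7 are the positions of an indole that electrophilic substitution reaches last, so these two C–Br bonds must come with the arene, where they stand para to each other on either side of the ring-fusion carbons. The bromines on C3 and C2 could in principle be added to a finished indole, but the second substitution (C2) is the less dependable one, and an N–H 2,3-dibromoindole is electron-rich and sensitive to acid, light and air, so it should be set free last and under mild conditions. Once the C(sp2)–Br bonds are present they exclude alkyllithium reagents (bromine–lithium exchange), cross-coupling on zerovalent palladium, reducing metals and hydrogenation. The feature that opens a way through is the vicinal pair C2–Br/C3–Br next to N1. C2 with its bromine is a 1-bromoalkyne carbon in disguise, C3–Br can be the electrophile that triggers ring closure, and N1–C2 is the bond made when an ortho nitrogen closes ring B onto that alkyne. What remains, C7a(N)–C3a(C) flanked by C7–Br and C4–Br, is a 1,4-dibromobenzene carrying nitrogen and carbon on its 2- and 3-positions.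

## Retrosynthesis

**14 ⇒ 13.** The first cut is N1–S, leading back to 2,3,4,7-tetrabromo-1-(methylsulfonyl)indole 13. The sulfonyl group does three jobs. It makes the nitrogen of the ring-closing step a nitrogen nucleophile (an amide or carbamate would close through oxygen, a free aniline would be brominated on nitrogen or ring). It tempers the dibromopyrrole ring until the end. It can be removed by a nucleophile at sulfur with no reagent that attacks C–Br. The price is one step, and the forward reaction only has to cleave N–S faster than it touches C2–Br.

**13 ⇒ 11 + 9.** Ring B is opened by cutting N1–C2 and C3–Br together. This gives N-[3,6-dibromo-2-(bromoethynyl)phenyl]methanesulfonamide 11 and an electrophilic bromine donor, N-bromosuccinimide 9. The neighbouring cuts are weaker. Removing C2–Br and C3–Br from a preformed indole leaves both to the order of electrophilic substitution. Cutting N1–C7a calls for a metal-catalysed amination on a ring that carries two C–Br bonds of its own. The chosen cut places each ring-B bromine by the connectivity of the precursor and reduces the bicycle to an ortho-disubstituted benzene. The forward reaction must deliver electrophilic bromine to the triple bond and not to the arene, and nitrogen must close 5-endo on the bromine-bearing carbon.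

**11 ⇒ 8 + 9.** The C(sp)–Br bond is cut next, giving N-(3,6-dibromo-2-ethynylphenyl)methanesulfonamide 8 and a second equivalent of 9. The alternative, dehydrobromination of a 1,1-dibromoalkene, needs a base that also deprotonates the sulfonamide and could close the ring before the electrophile arrives. Silver-catalysed bromination of the terminal alkyne is neutral. The simplification is only one atom, but it turns an unusual group into an ordinary terminal alkyne. The forward step has to stop at monobromination of the alkyne terminus.

**8 ⇒ 6 + 7.** The triple bond is cut between its two carbons. The ring-side carbon is the formyl carbon of N-(3,6-dibromo-2-formylphenyl)methanesulfonamide 6, and the terminal carbon comes from dimethyl (1-diazo-2-oxopropyl)phosphonate 7. Cutting between ring and alkyne (a Sonogashira coupling) would need a third, more reactive halogen at the most crowded position and zerovalent palladium beside two aryl bromides. A dibromoolefination followed by an alkyllithium would exchange those bromides. The aldehyde route needs only a carbonate base in an alcohol solvent. It asks that a di-ortho-substituted aldehyde with an acidic N–H neighbour still accepts the phosphonate anion.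

**6 ⇒ 4 + 5.** The aryl C–N bond is cut to 3,6-dibromo-2-fluorobenzaldehyde 4 and methanesulfonamide 5. The formyl group that later becomes the alkyne is also the activating group an ortho fluorine needs for addition–elimination, so one substituent serves twice. Metal-catalysed amination is excluded by the bromines, and nitration–reduction of a dibromobenzaldehyde would not single out this position. The forward reaction must displace fluoride and leave the bromide on the other side of the aldehyde alone, which the leaving-group order of this mechanism (fluoride far ahead of bromide) should ensure.

**4 ⇒ 1.** Finally the formyl carbon is removed, leaving 1,4-dibromo-2-fluorobenzene 1, a bulk chemical. Aldehyde 4 is itself sold, so the route could start one step later. The carbon to be formylated is the only one flanked by two halogens and therefore the most acidic. A lithium amide deprotonates it, whereas an alkyllithium would attack a bromine. The forward step must keep (3,6-dibromo-2-fluorophenyl)lithium 2 cold enough not to eliminate to an aryne, and its formamide adduct, lithium hemiaminolate 3, releases 4 on work-up.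

## Roads not taken

**Alternative 1:** Diels–Alder construction of ring A with loss of a sulfonyl bridge.
- **Cut:** C3a–C4 and C7–C7a, so ring A is built onto a preformed five-membered nitrogen ring.
- **Forward key step:** 2,5-dibromothiophene 1,1-dioxide A1 would react as an electron-poor diene with the enecarbamate tert-butyl 2,3-dihydro-1H-pyrrole-1-carboxylate A2. Cycloaddition of A1 to the alkene of A2 and cheletropic loss of the sulfonyl bridge would give cis-fused tert-butyl 4,7-dibromo-2,3,3a,7a-tetrahydro-1H-indole-1-carboxylate A3 as a racemate.
- **Merits:** the C4 and C7 bromines arrive by connectivity, the electronic pairing of diene and dienophile is favourable, and both partners are small.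
- **Weak points:**
  - Dioxides of the type of A1 dimerise readily.
  - A3 is at the wrong oxidation level in both rings, and its two stereocentres are made only to be destroyed.
  - Aromatising ring A by dehydrogenation competes with dehydrobromination, which would cost one of the bromines.
  - After dehydrogenation of both rings and carbamate removal the sequence reaches only 4,7-dibromoindole A4. A single Bartoli indole synthesis from 1,4-dibromo-2-nitrobenzene A5 should give A4 as well, so the cycloaddition buys little.
  - From A4 both ring-B bromines must still be introduced by electrophilic substitution.
- **Comparison:** A5 → A4 → 14 would be clearly shorter than the six steps planned here. Against that, the chosen plan does not depend on the second bromination (C2) of an unprotected 3-bromoindole, which has to compete with oxidation of the pyrrole ring and with attack on ring A. It also keeps nitrogen sulfonylated until the final mild step and fixes the position of every bromine by construction, so the substitution pattern of 14 is not in doubt.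

**Alternative 2:** Ruthenium-catalysed [2+2+2] cycloaddition.
- **Cut:** three bonds of ring A at once, C3a–C7a, C4–C5 and C6–C7.
- **Forward key step:** the diyne N-(bromoethynyl)-N-(4-bromobut-3-yn-1-yl)-4-methylbenzenesulfonamide A6 would be cyclotrimerised with acetylene A7 under the catalyst Cp*RuCl(cod) A8 to give 4,7-dibromo-1-(4-methylphenylsulfonyl)indoline A9, closing both rings in one operation.
- **Merits:** high bond count per step, atom economy, and a catalyst class, to which A8 belongs, that is known to carry halogen-terminated diynes through to halogenated arenes.
- **Weak points:**
  - A6 contains a bromine-terminated ynamide, a strongly polarised and probably fragile group whose preparation would itself need several steps.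
  - The gaseous partner A7 must outcompete self-trimerisation of the diyne.
  - A9 is an indoline, so ring B must be oxidised, the arenesulfonyl group removed, and C3 and C2 brominated by substitution, as in Alternative 1.
- **Comparison:** the key step is more convergent than any single step of the chosen plan, but the sequence as a whole would be longer, rests on a precursor of doubtful stability, and again leaves the ring-B bromines to substitution chemistry. The chosen plan closes only one ring, but from robust intermediates and directly at the indole oxidation level.

**Alternative 3:** Bergman cycloaromatisation with bromine-atom capture.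
- **Cut:** C5–C6, together with both benzenoid C–Br bonds.
- **Forward key step:** heating 2,3-diethynyl-1-(4-methylphenylsulfonyl)pyrrole A10 in bromotrichloromethane A11 would form ring A as a para-benzyne-type diradical that takes a bromine atom from A11 at C4 and at C7, giving 4,7-dibromo-1-(4-methylphenylsulfonyl)indole A12.
- **Merits:** ring formation and two C–Br bonds in one step, and a product already at the indole oxidation level with nitrogen protected, which is better than Alternatives 1 and 2.
- **Weak points:**
  - An enediyne whose double bond belongs to a five-membered heteroarene holds its alkyne termini far apart, so cyclisation should need temperatures at which terminal diynes polymerise.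
  - Each radical site can take bromine, a trichloromethyl group or hydrogen, so mixtures are expected, and the trichloromethyl radical left by A11 also adds to alkynes.
  - A10 needs a doubly halogenated pyrrole and two couplings.
  - A12 must still be desulfonylated to A4 and brominated twice.
- **Comparison:** the step is elegant but offers the least control of the four plans. The chosen route uses only polar, low-temperature reactions with predictable site selectivity.

Key step: step 5

## Route

Remark: equivalents, temperatures and solvent ratios in the Conditions lines are planned values.

Step 1
Reactants: 1 1,4-dibromo-2-fluorobenzene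
Product: 4 3,6-dibromo-2-fluorobenzaldehyde, via aryllithium 2 (not isolated), via lithium hemiaminolate 3 (not isolated)
Conditions: LiN(iPr)2 (1.05 equiv), THF, −78 °C; DMF (1.5 equiv), −78 °C; aq. NH4Cl
Reagents that add atoms: N,N-dimethylformamide, CN(C)C=O
Why: Directed ortho-lithiation: the C–H between fluorine and bromine is the most acidic in 1, LiN(iPr)2 deprotonates it without bromine–lithium exchange, and at −78 °C aryllithium 2 should neither eliminate to a benzyne nor undergo halogen migration. Formylation with DMF stops at hemiaminolate 3, which releases aldehyde 4 only on aqueous work-up.

Step 2
Reactants: 4 3,6-dibromo-2-fluorobenzaldehyde; 5 methanesulfonamide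
Product: 6 N-(3,6-dibromo-2-formylphenyl)methanesulfonamide
Conditions: 5 (1.5 equiv), K2CO3 (2.5 equiv), DMSO, 80 °C; aq. HCl to pH 3
Reagents that add atoms: methanesulfonamide (5), CS(N)(=O)=O
Why: Nucleophilic aromatic substitution by addition–elimination: the fluorine is activated by the ortho formyl group and the adjacent bromine, and in this mechanism fluoride leaves far faster than the bromide that is also ortho to the aldehyde. The product is present as its potassium salt, which does not arylate a second time and is released on acidification.

Step 3
Reactants: 6 N-(3,6-dibromo-2-formylphenyl)methanesulfonamide; 7 dimethyl (1-diazo-2-oxopropyl)phosphonate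
Product: 8 N-(3,6-dibromo-2-ethynylphenyl)methanesulfonamide
Conditions: 7 (1.5 equiv), K2CO3 (3 equiv), MeOH, 0 °C to rt; aq. NH4Cl
Reagents that add atoms: dimethyl (1-diazo-2-oxopropyl)phosphonate (7), COP(=O)(OC)C(=[N+]=[N-])C(C)=O
Why: Seyferth–Gilbert homologation in the Ohira–Bestmann form: methanolysis of 7 frees the diazomethylphosphonate anion, which adds to the aldehyde, and loss of dimethyl phosphate and N2 with a 1,2-hydrogen shift gives the terminal alkyne. Carbonate in methanol touches neither the C–Br bonds nor the sulfonamide, which an alkyllithium-based homologation could not guarantee.

Step 4
Reactants: 8 N-(3,6-dibromo-2-ethynylphenyl)methanesulfonamide; 9 N-bromosuccinimide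
Product: 11 N-[3,6-dibromo-2-(bromoethynyl)phenyl]methanesulfonamide, via silver acetylide 10 (not isolated)
Conditions: 9 (1.1 equiv), AgNO3 (10 mol %), acetone, rt, dark
Reagents that add atoms: N-bromosuccinimide (9), O=C1CCC(=O)N1Br
Why: Silver-catalysed bromination of a terminal alkyne: AgNO3 forms acetylide 10, which 9 brominates at carbon with return of the silver salt. The conditions are neutral and compatible with N–H sulfonamides and aryl bromides, and one equivalent of 9 at room temperature should leave the much less reactive bromoalkyne product untouched.

Step 5
Reactants: 11 N-[3,6-dibromo-2-(bromoethynyl)phenyl]methanesulfonamide; 9 N-bromosuccinimide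
Product: 13 2,3,4,7-tetrabromo-1-(methylsulfonyl)indole, via bromirenium ion 12 (not isolated)
Conditions: 9 (1.2 equiv), K2CO3 (1.5 equiv), dry MeCN, 0 °C to rt, dark
Reagents that add atoms: N-bromosuccinimide (9), O=C1CCC(=O)N1Br
Why: This is an electrophilic aminobromination of an alkyne by an ortho sulfonamide, the bromine counterpart of the established halocyclization of 2-alkynyl sulfonanilides to 3-haloindoles, applied here to an alkyne whose far carbon already bears bromine. Reagent 9 transfers electrophilic bromine to the triple bond of 11 to give bridged ion 12, with the new bromine on the ring-side carbon; nitrogen, held over the far carbon by the ortho tether, opens the ion anti at that carbon, and K2CO3 takes up the proton while also ionising part of the acidic sulfonamide and so raising its nucleophilicity. The closure is 5-endo-dig and forms ring B, making N1–C2 and C3–Br in one operation. The only other mode, 4-exo-dig at the ring-side carbon, would give a strained benzazetine, so the regiochemistry of N–C bond formation is fixed by geometry. Opening at the far carbon is also electronically matched, because the bromine already there stabilises developing positive charge by lone-pair donation. No stereocentre is formed; the anti arrangement of nitrogen and bromine across the former alkyne becomes the C2–C3 double bond of the indole. The selectivity required is attack of electrophilic bromine on the alkyne in preference to the arene carbon para to nitrogen (the future C5), and the sulfonyl group together with the two ring bromines deactivates the arene enough to secure it. Product 13 has no remaining position that is nucleophilic toward 9, so over-bromination is not expected.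

Step 6
Reactants: 13 2,3,4,7-tetrabromo-1-(methylsulfonyl)indole
Product: 14 2,3,4,7-tetrabromoindole
Conditions: Cs2CO3 (3 equiv), THF/MeOH 2:1, rt; aq. NH4Cl; dark
Reagents that add atoms: none
Why: Methanolysis of an N-sulfonyl indole with Cs2CO3: methoxide attacks sulfur and expels the indolide, a good leaving group here because four bromines stabilise it, so cleavage should proceed at room temperature. Aryl and heteroaryl bromides are inert to carbonate in methanol at this temperature, and the work-up is kept neutral and dark because free 2,3-dibromoindoles are sensitive.

## Compound list

1 | 1,4-dibromo-2-fluorobenzene | Fc1cc(Br)ccc1Br | starting material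
2 | (3,6-dibromo-2-fluorophenyl)lithium | [Li]c1c(F)c(Br)ccc1Br | intermediate
3 | lithium (3,6-dibromo-2-fluorophenyl)(dimethylamino)methanolate (racemic) | [Li]OC(N(C)C)c1c(F)c(Br)ccc1Br | intermediate
4 | 3,6-dibromo-2-fluorobenzaldehyde | O=Cc1c(F)c(Br)ccc1Br | intermediate
5 | methanesulfonamide | CS(N)(=O)=O | starting material
6 | N-(3,6-dibromo-2-formylphenyl)methanesulfonamide | CS(=O)(=O)Nc1c(Br)ccc(Br)c1C=O | intermediate
7 | dimethyl (1-diazo-2-oxopropyl)phosphonate | COP(=O)(OC)C(=[N+]=[N-])C(C)=O | starting material
8 | N-(3,6-dibromo-2-ethynylphenyl)methanesulfonamide | CS(=O)(=O)Nc1c(Br)ccc(Br)c1C#C | intermediate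
9 | N-bromosuccinimide | O=C1CCC(=O)N1Br | starting material
10 | {[3,6-dibromo-2-(methanesulfonamido)phenyl]ethynyl}silver (silver acetylide of 8) | CS(=O)(=O)Nc1c(Br)ccc(Br)c1C#C[Ag] | intermediate
11 | N-[3,6-dibromo-2-(bromoethynyl)phenyl]methanesulfonamide | CS(=O)(=O)Nc1c(Br)ccc(Br)c1C#CBr | intermediate
12 | 2-bromo-3-[3,6-dibromo-2-(methanesulfonamido)phenyl]bromiren-1-ium (bridged bromonium ion) | CS(=O)(=O)Nc1c(Br)ccc(Br)c1C1=C(Br)[Br+]1 | intermediate
13 | 2,3,4,7-tetrabromo-1-(methylsulfonyl)indole | CS(=O)(=O)n1c(Br)c(Br)c2c(Br)ccc(Br)c12 | intermediate
14 | 2,3,4,7-tetrabromoindole | Brc1[nH]c2c(Br)ccc(Br)c2c1Br | target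

## Step count and risks

Total steps: 6. Longest linear sequence: 6 (1 → 14).

**Step 5 (key step).** Bromine transfer to the electron-poor bromoalkyne may be slow. N-bromination of the sulfonamide, hydration of the triple bond by adventitious water, or base-induced ring closure without capture of bromine at C3 could then outrun the aminobromination. The fallback separates ring closure from bromination and uses only known reaction types. Setting out from 11, Cs2CO3 in DMF at 20–60 °C should convert the sulfonamide anion into 2,4,7-tribromo-1-(methylsulfonyl)indole F1 by the known base-induced 5-endo-dig addition of an ortho sulfonamide to a 1-bromoalkyne. Cs2CO3 in THF/MeOH then removes the sulfonyl group from F1 to give 2,4,7-tribromoindole F2. One equivalent of 9 in DMF at 0 °C brominates F2 at its only open pyrrole position, C3, the classical site of electrophilic substitution of an N–H indole, and the sequence comes back to the route at 14. The C2 bromine is still placed by connectivity, and only the most reliable indole substitution is used for C3.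

**Step 3.** Addition of the diazomethylphosphonate anion to a di-ortho-substituted aldehyde may be slow, because under the basic conditions the ring carries an electron-releasing sulfonamide anion. Incomplete conversion or slow base-induced degradation would follow. The fallback sets out from 6 and avoids base in the carbon–carbon bond-forming event. Dibromoolefination with CBr4 and PPh3 in CH2Cl2 (Ramirez/Corey–Fuchs olefination, neutral, sulfonamide protonated) should give N-[3,6-dibromo-2-(2,2-dibromoethenyl)phenyl]methanesulfonamide F3. Brief treatment of F3 with DBU in DMSO at ambient temperature, the known dehydrobromination of aryl 1,1-dibromoalkenes to 1-bromoalkynes, should then give 11, where the fallback rejoins the route, bypassing 8 and step 4. The exposure to DBU must be short, since prolonged contact could start the anionic ring closure described under step 5.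

**Step 2.** Substitution by the weakly nucleophilic sulfonamide anion at a fluorine flanked on both sides may be incomplete. Reversible condensation at the aldehyde and attack at the bromine ortho to the formyl group are the competing processes. The fallback sets out from 4 and introduces nitrogen with a small, strong nucleophile. NaN3 in DMSO at about 50 °C should give 2-azido-3,6-dibromobenzaldehyde F4. Staudinger reduction of F4 with PPh3 in THF/H2O gives 2-amino-3,6-dibromobenzaldehyde F5, and sulfonylation of F5 with methanesulfonyl chloride in pyridine returns to the route at 6.

**Step 6.** Methoxide may add at C2 and displace bromide instead of attacking sulfur. The liberated, fairly acidic indolide may be N-methylated by the methyl methanesulfonate formed. The free 2,3-dibromoindole may degrade on prolonged basic exposure. The fallback changes the sulfonyl group to one that is removed without a nucleophile at sulfur. Setting out from 4, the same substitution with 2-(trimethylsilyl)ethanesulfonamide should give N-(3,6-dibromo-2-formylphenyl)-2-(trimethylsilyl)ethanesulfonamide F6. The same homologation of F6 with 7 gives N-(3,6-dibromo-2-ethynylphenyl)-2-(trimethylsilyl)ethanesulfonamide F7. AgNO3-catalysed bromination of F7 with 9 gives N-[3,6-dibromo-2-(bromoethynyl)phenyl]-2-(trimethylsilyl)ethanesulfonamide F8. Bromocyclisation of F8 with 9 and K2CO3 gives 2,3,4,7-tetrabromo-1-{[2-(trimethylsilyl)ethyl]sulfonyl}indole F9. Tetrabutylammonium fluoride in THF at room temperature then removes the group from F9 by fluoride-triggered β-elimination, without methoxide and without an alkylating by-product, and the fallback comes back to the route at 14.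

## Further compounds

F1 | step 5 | 2,4,7-tribromo-1-(methylsulfonyl)indole | CS(=O)(=O)n1c(Br)cc2c(Br)ccc(Br)c12
F2 | step 5 | 2,4,7-tribromoindole | Brc1cc2c(Br)ccc(Br)c2[nH]1
F3 | step 3 | N-[3,6-dibromo-2-(2,2-dibromoethenyl)phenyl]methanesulfonamide | CS(=O)(=O)Nc1c(Br)ccc(Br)c1C=C(Br)Br
F4 | step 2 | 2-azido-3,6-dibromobenzaldehyde | [N-]=[N+]=Nc1c(Br)ccc(Br)c1C=O
F5 | step 2 | 2-amino-3,6-dibromobenzaldehyde | Nc1c(Br)ccc(Br)c1C=O
F6 | step 6 | N-(3,6-dibromo-2-formylphenyl)-2-(trimethylsilyl)ethanesulfonamide | C[Si](C)(C)CCS(=O)(=O)Nc1c(Br)ccc(Br)c1C=O
F7 | step 6 | N-(3,6-dibromo-2-ethynylphenyl)-2-(trimethylsilyl)ethanesulfonamide | C[Si](C)(C)CCS(=O)(=O)Nc1c(Br)ccc(Br)c1C#C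
F8 | step 6 | N-[3,6-dibromo-2-(bromoethynyl)phenyl]-2-(trimethylsilyl)ethanesulfonamide | C[Si](C)(C)CCS(=O)(=O)Nc1c(Br)ccc(Br)c1C#CBr
F9 | step 6 | 2,3,4,7-tetrabromo-1-{[2-(trimethylsilyl)ethyl]sulfonyl}indole | C[Si](C)(C)CCS(=O)(=O)n1c(Br)c(Br)c2c(Br)ccc(Br)c12
A1 | alternative 1 | 2,5-dibromothiophene 1,1-dioxide | O=S1(=O)C(Br)=CC=C1Br
A2 | alternative 1 | tert-butyl 2,3-dihydro-1H-pyrrole-1-carboxylate | CC(C)(C)OC(=O)N1CCC=C1
A3 | alternative 1 | tert-butyl cis-4,7-dibromo-2,3,3a,7a-tetrahydro-1H-indole-1-carboxylate (racemic, one enantiomer drawn) | CC(C)(C)OC(=O)N1CC[C@H]2C(Br)=CC=C(Br)[C@@H]12
A4 | alternative 1 | 4,7-dibromoindole | Brc1ccc(Br)c2[nH]ccc12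
A5 | alternative 1 | 1,4-dibromo-2-nitrobenzene | O=[N+]([O-])c1cc(Br)ccc1Br
A6 | alternative 2 | N-(bromoethynyl)-N-(4-bromobut-3-yn-1-yl)-4-methylbenzenesulfonamide | Cc1ccc(cc1)S(=O)(=O)N(CCC#CBr)C#CBr
A7 | alternative 2 | acetylene | C#C
A8 | alternative 2 | chloro(cycloocta-1,5-diene)(pentamethylcyclopentadienyl)ruthenium, Cp*RuCl(cod) | C[c-]1c(C)c(C)c(C)c1C.[Cl-].[Ru+2].C1/C=C\CC/C=C\C1
A9 | alternative 2 | 4,7-dibromo-1-(4-methylphenylsulfonyl)indoline | Cc1ccc(cc1)S(=O)(=O)N1CCc2c(Br)ccc(Br)c12
A10 | alternative 3 | 2,3-diethynyl-1-(4-methylphenylsulfonyl)pyrrole | Cc1ccc(cc1)S(=O)(=O)n1ccc(C#C)c1C#C
A11 | alternative 3 | bromotrichloromethane | ClC(Cl)(Cl)Br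
A12 | alternative 3 | 4,7-dibromo-1-(4-methylphenylsulfonyl)indole | Cc1ccc(cc1)S(=O)(=O)n1ccc2c(Br)ccc(Br)c12
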